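The decalin is disconnected across the ring fusion at C5–C10 and at C1–C2. The C9 oxygen lies next to C10, so a C9 vinyl ketone can act as dienophile (C10/C1) towards a tethered diene that brings C2–C5 with the methyls C15 (on C4) and C14 (on C5). One chiral-Lewis-acid intramolecular Diels–Alder reaction of the achiral trienone 16 closes rings A and B, sets the quaternary C5 and leaves a C3=C4 alkene for α-face hydroboration and a C9 ketone for C10 epimerisation and for the C8/C9 ketol. Trienone 16 is built as a single (7E) isomer through a chelation-controlled (Z)-enol triflate.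

Key step: step 11

Numbering used throughout: ring A = C1, C2, C3, C4, C5, C10; ring B = C5, C6, C7, C8, C9, C10; C14 is the methyl on C5, C15 the methyl on C4; β is the face of C14, α the opposite face.

Assumption: one enantiomer of the oxazaborolidine is taken to deliver the (4aS,8aS) adduct 17; the sense of induction is to be established on the first run.

Remark: angelic acid and (2E)-3-methylpent-2-enoic acid are taken as purchased.

Step 1
Reactants: 1 ethyl 2-methyl-3-oxobutanoate; 2 allyl bromide
Product: 4 ethyl 2-methyl-3-oxohept-6-enoate (racemic at C2), via sodium lithium dianion 3 (not isolated)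
Conditions: NaH, THF, 0 °C; n-BuLi, 0 °C; then allyl bromide, 0 °C → rt
Reagents that add atoms: none
Why: γ-Alkylation of a β-keto ester dianion, in which the second deprotonation creates the more nucleophilic terminal carbon that alone attacks the allylic bromide (SN2); the C2 centre is racemic and is erased in step 2.

Step 2
Reactants: 4 ethyl 2-methyl-3-oxohept-6-enoate
Product: 6 ethyl (2Z)-2-methyl-3-{[(trifluoromethyl)sulfonyl]oxy}hepta-2,6-dienoate, via sodium (Z)-enolate 5 (not isolated)
Conditions: NaH, Et2O, 0 °C; then Tf2O, −20 → 0 °C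
Reagents that add atoms: trifluoromethanesulfonic anhydride, O=S(=O)(OS(=O)(=O)C(F)(F)F)C(F)(F)F
Why: O-Triflation of the sodium enolate, whose Na+ chelate between enolate and ester oxygens fixes the (Z) geometry (TfO cis to CO2Et).

Step 3
Reactants: 6 ethyl (2Z)-2-methyl-3-{[(trifluoromethyl)sulfonyl]oxy}hepta-2,6-dienoate
Product: 7 ethyl (2E)-2,3-dimethylhepta-2,6-dienoate
Conditions: MeMgBr, Fe(acac)3 (5 mol %), THF/NMP, −30 °C
Reagents that add atoms: methylmagnesium bromide, C[Mg]Br
Why: Iron-catalysed Kumada-type cross-coupling of an enol triflate, which proceeds with retention of alkene geometry and so places the butenyl chain trans to the ester; ester and terminal alkene are inert at this temperature.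

Step 4
Reactants: 7 ethyl (2E)-2,3-dimethylhepta-2,6-dienoate
Product: 9 ethyl (2E)-7-hydroxy-2,3-dimethylhept-2-enoate, via B-alkyl-9-BBN 8 (not isolated)
Conditions: 9-BBN, THF, 0 °C → rt; then H2O2, aq. NaOAc, 0 °C → rt
Reagents that add atoms: hydrogen peroxide, OO
Why: Anti-Markovnikov hydroboration–oxidation, in which 9-BBN reacts only with the monosubstituted alkene and not with the tetrasubstituted, electron-poor enoate.

Step 5
Reactants: 9 ethyl (2E)-7-hydroxy-2,3-dimethylhept-2-enoate
Product: 10 (2E)-2,3-dimethylhept-2-ene-1,7-diol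
Conditions: i-Bu2AlH, CH2Cl2, −78 → 0 °C
Reagents that add atoms: none
Why: 1,2-Reduction of the conjugated ester by an aluminium hydride gives the allylic alcohol without touching the alkene geometry.

Step 6
Reactants: 10 (2E)-2,3-dimethylhept-2-ene-1,7-diol
Product: 11 (2E)-7-hydroxy-2,3-dimethylhept-2-enal
Conditions: MnO2, CH2Cl2, rt
Reagents that add atoms: none
Why: Chemoselective allylic oxidation, since MnO2 oxidises the allylic alcohol and leaves the saturated primary alcohol.

Step 7
Reactants: 11 (2E)-7-hydroxy-2,3-dimethylhept-2-enal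
Product: 12 (5E)-5,6-dimethylocta-5,7-dien-1-ol
Conditions: Ph3PCH3Br, KN(SiMe3)2, THF, −78 → 0 °C
Reagents that add atoms: methyltriphenylphosphonium bromide, C[P+](c1ccccc1)(c1ccccc1)c1ccccc1.[Br-]
Why: Wittig methylenation of the enal with excess ylide (one equivalent is absorbed by the free hydroxyl) builds the diene and leaves the tetrasubstituted alkene geometry untouched.

Step 8
Reactants: 12 (5E)-5,6-dimethylocta-5,7-dien-1-ol
Product: 13 (5E)-5,6-dimethylocta-5,7-dienal
Conditions: Dess–Martin periodinane, pyridine, CH2Cl2, 0 °C → rt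
Reagents that add atoms: none
Why: Dess–Martin oxidation of the primary alcohol under buffered conditions that spare the acid-sensitive diene.

Step 9
Reactants: 13 (5E)-5,6-dimethylocta-5,7-dienal; 14 vinylmagnesium bromide
Product: 15 (7E)-7,8-dimethyldeca-1,7,9-trien-3-ol (racemic)
Conditions: THF, −78 °C
Reagents that add atoms: none
Why: Grignard 1,2-addition to the aldehyde; the new carbinol centre is racemic and is removed in step 10.

Step 10
Reactants: 15 (7E)-7,8-dimethyldeca-1,7,9-trien-3-ol
Product: 16 (7E)-7,8-dimethyldeca-1,7,9-trien-3-one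
Conditions: Dess–Martin periodinane, pyridine, CH2Cl2, 0 °C; used at once
Reagents that add atoms: none
Why: Dess–Martin oxidation of the allylic alcohol gives the vinyl ketone under non-nucleophilic conditions that avoid conjugate addition and polymerisation.

Step 11
Reactants: 16 (7E)-7,8-dimethyldeca-1,7,9-trien-3-one
Product: 17 (4aS,8aS)-4a,5-dimethyl-3,4,4a,7,8,8a-hexahydronaphthalen-1(2H)-one (cis-fused 4,5-dimethyldecal-3-en-9-one; 10β-H)
Conditions: the appropriate enantiomer of 3,3-diphenyl-1-(o-tolyl)tetrahydro-1H,3H-pyrrolo[1,2-c][1,3,2]oxazaborole (20 mol %), HN(SO2CF3)2 (18 mol %), CH2Cl2, −78 → −20 °C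
Reagents that add atoms: none
Why: Proposed new method: the cationic boron of the triflimide-activated oxazaborolidine binds the C9 carbonyl oxygen, lowers the LUMO of the vinyl ketone, and the tethered s-cis diene adds in one concerted, asynchronous [4+2] event (C1–C2 bonding ahead of C5–C10); the closest known reaction types are oxazaborolidinium-catalysed intermolecular Diels–Alder reactions of vinyl ketones and achiral Lewis-acid-promoted intramolecular Diels–Alder reactions of deca-1,7,9-trien-3-ones, not yet combined on a diene whose reacting terminus is fully substituted. Ring A (C1, C2, C3, C4, C5, C10) is the cyclohexene made by the cycloaddition, and ring B (C5 to C10) closes in the same event as a six-membered ring because three methylenes and the carbonyl bridge the diene terminus C5 and the dienophile carbon C10. C5 is set by the catalyst, whose aryl groups leave one enantiotopic face of the bound enone open to the diene, and C10 is set relative to C5 by the endo position of the tether carbonyl, which with the (7E) diene puts H10 cis to C14. The step needs endo and enantioface selectivity, expected from Lewis-acid-enhanced secondary overlap within the short tether and from single-point binding of an unhindered ketone; regiochemistry is dictated by the tether. The inside methyl on the diene terminus hinders the s-cis alignment, which the strong triflimide activation and the intramolecularity are meant to offset.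

Step 12
Reactants: 17 cis-fused 4,5-dimethyldecal-3-en-9-one
Product: 18 (4aS,8aR)-4a,5-dimethyl-3,4,4a,7,8,8a-hexahydronaphthalen-1(2H)-one (trans-fused; 10α-H)
Conditions: NaOMe (0.2 equiv), MeOH, rt
Reagents that add atoms: none
Why: Base-mediated epimerisation through the C9 enolate, in which C10 is the only enolisable stereocentre and should equilibrate towards the trans-fused ketone (one gauche interaction fewer); recovered cis ketone is resubmitted.

Step 13
Reactants: 18 trans-fused 4,5-dimethyldecal-3-en-9-one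
Product: 19 trans-fused 4,5-dimethyldecal-3-en-9β-ol (axial hydroxyl; 10α-H)
Conditions: LiBH(s-Bu)3, THF, −78 °C; then NaOH, H2O2
Reagents that add atoms: none
Why: Bulky-hydride reduction, in which the β face of the C9 carbonyl is blocked by the 1,3-diaxial C14 methyl, so hydride enters from the α face and gives the axial 9β alcohol that masks C9 during the hydroboration.

Step 14
Reactants: 19 trans-fused 4,5-dimethyldecal-3-en-9β-ol
Product: 21 4β,5β-dimethyl-trans-decalin-3α,9β-diol (10α-H), via 3α-boryl 9-O-boryl adduct 20 (not isolated)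
Conditions: BH3·SMe2, THF, 0 °C → rt; then NaOH, H2O2, 0 °C → rt
Reagents that add atoms: hydrogen peroxide, OO
Why: Hydroboration–oxidation (syn addition), with boron going to the less substituted C3 and hydrogen to C4 from the α face, anti to the pseudo-axial C14 methyl on the neighbouring C5, which sets 3α-OH and the 4β-methyl (C15 cis to C14) together.

Step 15
Reactants: 21 4β,5β-dimethyl-trans-decalin-3α,9β-diol
Product: 22 3α-(tert-butyldimethylsilyloxy)-4β,5β-dimethyl-trans-decalin-9β-ol
Conditions: TBSCl, imidazole, DMF, rt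
Reagents that add atoms: tert-butyldimethylsilyl chloride, CC(C)(C)[Si](C)(C)Cl
Why: Selective silylation, since the equatorial 3α-hydroxyl reacts while the axial 9β-hydroxyl, 1,3-diaxial to C14, is too hindered for this reagent.

Step 16
Reactants: 22 3α-(tert-butyldimethylsilyloxy)-4β,5β-dimethyl-trans-decalin-9β-ol
Product: 23 3α-(tert-butyldimethylsilyloxy)-4β,5β-dimethyl-trans-decalin-9-one
Conditions: Dess–Martin periodinane, pyridine, CH2Cl2, rt
Reagents that add atoms: none
Why: Dess–Martin oxidation of the strained axial alcohol returns the C9 ketone under non-enolising conditions, so the trans ring fusion is kept.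

Step 17
Reactants: 23 3α-(tert-butyldimethylsilyloxy)-4β,5β-dimethyl-trans-decalin-9-one
Product: 25 3α-(tert-butyldimethylsilyloxy)-4β,5β-dimethyl-trans-decal-8-en-9-yl trifluoromethanesulfonate, via lithium C8 enolate 24 (not isolated)
Conditions: LiN(i-Pr)2, THF, −78 °C; then PhNTf2, −78 → 0 °C
Reagents that add atoms: N-phenylbis(trifluoromethanesulfonimide), O=S(=O)(N(c1ccccc1)S(=O)(=O)C(F)(F)F)C(F)(F)F
Why: Kinetic deprotonation at the C8 methylene in preference to the C10 ring-fusion methine, followed by O-triflation of the enolate, gives the C8=C9 enol triflate.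

Step 18
Reactants: 25 enol triflate
Product: 26 3α-(tert-butyldimethylsilyloxy)-4β,5β-dimethyl-trans-decal-8-ene
Conditions: Pd(OAc)2 (5 mol %), PPh3, n-Bu3N, HCO2H, DMF, 60 °C
Reagents that add atoms: none
Why: Palladium-catalysed formate reduction of the enol triflate (oxidative addition, formate decarboxylation, C–H reductive elimination) gives the C8=C9 alkene with no change at C10.

Step 19
Reactants: 26 3α-(tert-butyldimethylsilyloxy)-4β,5β-dimethyl-trans-decal-8-ene
Product: 27 3α-(tert-butyldimethylsilyloxy)-4β,5β-dimethyl-trans-decalin-8α,9α-diol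
Conditions: OsO4 (2 mol %), NMO, acetone/H2O, rt
Reagents that add atoms: N-methylmorpholine N-oxide, C[N+]1([O-])CCOCC1; water, O
Why: Catalytic OsO4 syn-dihydroxylation from the α face, because the β face at C9 is shielded by the axial C14 methyl, which sets the equatorial 9α-OH of the target and an axial 8α-OH.

Step 20
Reactants: 27 8α,9α-diol
Product: 29 3α-(tert-butyldimethylsilyloxy)-9α-hydroxy-4β,5β-dimethyl-trans-decalin-8-one, via 8α,9α-O-dibutylstannylene acetal 28 (not isolated)
Conditions: Bu2SnO, toluene, reflux (−H2O); then Br2, 4 Å molecular sieves, CH2Cl2, rt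
Reagents that add atoms: none
Why: Brominolysis of the stannylene acetal of a cis-1,2-diol oxidises the axial hydroxyl, here O8 with its accessible equatorial carbinol hydrogen, and leaves the equatorial 9α-hydroxyl.

Step 21
Reactants: 29 9α-hydroxy-8-ketone
Product: 30 3α-(tert-butyldimethylsilyloxy)-9α-(triethylsilyloxy)-4β,5β-dimethyl-trans-decalin-8-one
Conditions: Et3SiCl, imidazole, DMF, 0 °C → rt
Reagents that add atoms: chlorotriethylsilane, CC[Si](CC)(CC)Cl
Why: Silylation of the ketol hydroxyl protects O9 and blocks enediol isomerisation during the enolate chemistry that follows.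

Step 22
Reactants: 30 9α-(triethylsilyloxy)-8-ketone; 31 2-bromopropene
Product: 33 3α-(tert-butyldimethylsilyloxy)-9α-(triethylsilyloxy)-4β,5β-dimethyl-7α-(prop-1-en-2-yl)-trans-decalin-8-one, via lithium C7 enolate 32 (not isolated)
Conditions: LiN(SiMe3)2 (2.2 equiv), toluene/THF, −78 → 0 °C; Pd(OAc)2 (5 mol %), [HP(t-Bu)3]BF4 (10 mol %), 2-bromopropene, rt; AcOH, −78 °C
Reagents that add atoms: none
Why: Palladium-catalysed α-alkenylation of a ketone enolate, in which the base removes a C7 methylene proton (C9 bears the silyloxy group and is hindered), 2-bromopropene adds oxidatively to zerovalent palladium and reductive elimination forms C7–C11; kinetic α-protonation of the product dienolate should give the β,γ-unsaturated ketone with the isopropenyl group equatorial (7α), which is also the thermodynamically preferred C7 epimer.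

Step 23
Reactants: 33 bis-silyl ether
Product: 34 3α-(tert-butyldimethylsilyloxy)-9α-hydroxy-4β,5β-dimethyl-7α-(prop-1-en-2-yl)-trans-decalin-8-one
Conditions: PPTS (cat.), MeOH/CH2Cl2, 0 °C
Reagents that add atoms: none
Why: Acid-catalysed methanolysis removes the triethylsilyl ether selectively, while the bulkier tert-butyldimethylsilyl ether at O3 survives.

Step 24
Reactants: 34 9α-alcohol; 35 (2E)-3-methylpent-2-enoic acid
Product: 36 3α-(tert-butyldimethylsilyloxy)-4β,5β-dimethyl-8-oxo-7α-(prop-1-en-2-yl)-trans-decalin-9α-yl (2E)-3-methylpent-2-enoate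
Conditions: DCC, DMAP (cat.), CH2Cl2, 0 °C → rt
Reagents that add atoms: none
Why: Steglich esterification of the equatorial 9α-hydroxyl, with carbodiimide activation at low temperature to keep the enoate geometry and the C7 centre intact.

Step 25
Reactants: 36 silyl ether ester
Product: 37 3α-hydroxy-4β,5β-dimethyl-8-oxo-7α-(prop-1-en-2-yl)-trans-decalin-9α-yl (2E)-3-methylpent-2-enoate
Conditions: HF·pyridine, pyridine, THF, 0 °C → rt
Reagents that add atoms: none
Why: Fluoride-mediated desilylation under buffered conditions that should leave the ester and the β,γ-unsaturated ketone unchanged.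

Step 26
Reactants: 37 3α-alcohol; 38 angelic acid [(2Z)-2-methylbut-2-enoic acid]
Product: 40 (1S,3S,4aR,5R,6R,8aR)-4a,5-dimethyl-6-{[(2Z)-2-methylbut-2-enoyl]oxy}-2-oxo-3-(prop-1-en-2-yl)decahydronaphthalen-1-yl (2E)-3-methylpent-2-enoate, via angelic 2,4,6-trichlorobenzoic anhydride 39 (not isolated)
Conditions: 2,4,6-trichlorobenzoyl chloride, Et3N, toluene, rt; then 37, toluene, 60 °C
Reagents that add atoms: none
Why: Yamaguchi-type esterification through the mixed anhydride of angelic acid, run without a nucleophilic catalyst because this variant transfers the angeloyl group without (Z)-to-(E) isomerisation; it completes the target.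

Compound list
1 | ethyl 2-methyl-3-oxobutanoate | CCOC(=O)C(C)C(C)=O | starting material
2 | allyl bromide | C=CCBr | starting material
3 | sodium lithium dianion of 1 | [Na+].[Li+].C=C([O-])C(C)=C([O-])OCC | intermediate
4 | ethyl 2-methyl-3-oxohept-6-enoate (racemic) | CCOC(=O)C(C)C(=O)CCC=C | intermediate
5 | sodium (Z)-enolate of 4 | [Na+].[O-]/C(CCC=C)=C(/C)C(=O)OCC | intermediate
6 | ethyl (2Z)-2-methyl-3-{[(trifluoromethyl)sulfonyl]oxy}hepta-2,6-dienoate | CCOC(=O)/C(C)=C(/CCC=C)OS(=O)(=O)C(F)(F)F | intermediate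
7 | ethyl (2E)-2,3-dimethylhepta-2,6-dienoate | CCOC(=O)/C(C)=C(\C)CCC=C | intermediate
8 | B-alkyl-9-BBN adduct of 7 | CCOC(=O)/C(C)=C(\C)CCCCB1C2CCCC1CCC2 | intermediate
9 | ethyl (2E)-7-hydroxy-2,3-dimethylhept-2-enoate | CCOC(=O)/C(C)=C(\C)CCCCO | intermediate
10 | (2E)-2,3-dimethylhept-2-ene-1,7-diol | OC/C(C)=C(\C)CCCCO | intermediate
11 | (2E)-7-hydroxy-2,3-dimethylhept-2-enal | O=C/C(C)=C(\C)CCCCO | intermediate
12 | (5E)-5,6-dimethylocta-5,7-dien-1-ol | C=C/C(C)=C(\C)CCCCO | intermediate
13 | (5E)-5,6-dimethylocta-5,7-dienal | C=C/C(C)=C(\C)CCCC=O | intermediate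
14 | vinylmagnesium bromide | C=C[Mg]Br | starting material
15 | (7E)-7,8-dimethyldeca-1,7,9-trien-3-ol (racemic) | C=C/C(C)=C(\C)CCCC(O)C=C | intermediate
16 | (7E)-7,8-dimethyldeca-1,7,9-trien-3-one | C=C/C(C)=C(\C)CCCC(=O)C=C | intermediate
17 | (4aS,8aS)-4a,5-dimethyl-3,4,4a,7,8,8a-hexahydronaphthalen-1(2H)-one (cis-fused) | C1C[C@]2(C)C(C)=CCC[C@@H]2C(=O)C1 | intermediate
18 | (4aS,8aR)-4a,5-dimethyl-3,4,4a,7,8,8a-hexahydronaphthalen-1(2H)-one (trans-fused) | C1C[C@]2(C)C(C)=CCC[C@H]2C(=O)C1 | intermediate
19 | trans-fused 4,5-dimethyldecal-3-en-9β-ol | C1C[C@]2(C)C(C)=CCC[C@H]2[C@@H](O)C1 | intermediate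
20 | 3α-boryl 9-O-boryl adduct of 19 (drawn as the monoalkylborane) | C1C[C@]2(C)[C@@H](C)[C@H](B)CC[C@H]2[C@@H](OB)C1 | intermediate
21 | 4β,5β-dimethyl-trans-decalin-3α,9β-diol | C1C[C@]2(C)[C@@H](C)[C@H](O)CC[C@H]2[C@@H](O)C1 | intermediate
22 | 3α-(tert-butyldimethylsilyloxy)-4β,5β-dimethyl-trans-decalin-9β-ol | C1C[C@]2(C)[C@@H](C)[C@H](O[Si](C)(C)C(C)(C)C)CC[C@H]2[C@@H](O)C1 | intermediate
23 | 3α-(tert-butyldimethylsilyloxy)-4β,5β-dimethyl-trans-decalin-9-one | C1C[C@]2(C)[C@@H](C)[C@H](O[Si](C)(C)C(C)(C)C)CC[C@H]2C(=O)C1 | intermediate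
24 | lithium C8 enolate of 23 | [Li+].C1C[C@]2(C)[C@@H](C)[C@H](O[Si](C)(C)C(C)(C)C)CC[C@H]2C([O-])=C1 | intermediate
25 | 3α-(tert-butyldimethylsilyloxy)-4β,5β-dimethyl-trans-decal-8-en-9-yl trifluoromethanesulfonate | C1C[C@]2(C)[C@@H](C)[C@H](O[Si](C)(C)C(C)(C)C)CC[C@H]2C(OS(=O)(=O)C(F)(F)F)=C1 | intermediate
26 | 3α-(tert-butyldimethylsilyloxy)-4β,5β-dimethyl-trans-decal-8-ene | C1C[C@]2(C)[C@@H](C)[C@H](O[Si](C)(C)C(C)(C)C)CC[C@H]2C=C1 | intermediate
27 | 3α-(tert-butyldimethylsilyloxy)-4β,5β-dimethyl-trans-decalin-8α,9α-diol | C1C[C@]2(C)[C@@H](C)[C@H](O[Si](C)(C)C(C)(C)C)CC[C@H]2[C@H](O)[C@@H]1O | intermediate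
28 | 8α,9α-O-dibutylstannylene acetal of 27 | C1C[C@]2(C)[C@@H](C)[C@H](O[Si](C)(C)C(C)(C)C)CC[C@H]2[C@H](O[Sn](CCCC)(CCCC)O3)[C@@H]13 | intermediate
29 | 3α-(tert-butyldimethylsilyloxy)-9α-hydroxy-4β,5β-dimethyl-trans-decalin-8-one | C1C[C@]2(C)[C@@H](C)[C@H](O[Si](C)(C)C(C)(C)C)CC[C@H]2[C@H](O)C1=O | intermediate
30 | 3α-(tert-butyldimethylsilyloxy)-9α-(triethylsilyloxy)-4β,5β-dimethyl-trans-decalin-8-one | C1C[C@]2(C)[C@@H](C)[C@H](O[Si](C)(C)C(C)(C)C)CC[C@H]2[C@H](O[Si](CC)(CC)CC)C1=O | intermediate
31 | 2-bromopropene | CC(Br)=C | starting material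
32 | lithium C7 enolate of 30 | [Li+].C=1C[C@]2(C)[C@@H](C)[C@H](O[Si](C)(C)C(C)(C)C)CC[C@H]2[C@H](O[Si](CC)(CC)CC)C=1[O-] | intermediate
33 | 3α-(tert-butyldimethylsilyloxy)-9α-(triethylsilyloxy)-4β,5β-dimethyl-7α-(prop-1-en-2-yl)-trans-decalin-8-one | C=C(C)[C@@H]1C[C@]2(C)[C@@H](C)[C@H](O[Si](C)(C)C(C)(C)C)CC[C@H]2[C@H](O[Si](CC)(CC)CC)C1=O | intermediate
34 | 3α-(tert-butyldimethylsilyloxy)-9α-hydroxy-4β,5β-dimethyl-7α-(prop-1-en-2-yl)-trans-decalin-8-one | C=C(C)[C@@H]1C[C@]2(C)[C@@H](C)[C@H](O[Si](C)(C)C(C)(C)C)CC[C@H]2[C@H](O)C1=O | intermediate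
35 | (2E)-3-methylpent-2-enoic acid | CC/C(C)=C/C(=O)O | starting material
36 | 3α-(tert-butyldimethylsilyloxy)-4β,5β-dimethyl-8-oxo-7α-(prop-1-en-2-yl)-trans-decalin-9α-yl (2E)-3-methylpent-2-enoate | C=C(C)[C@@H]1C[C@]2(C)[C@@H](C)[C@H](O[Si](C)(C)C(C)(C)C)CC[C@H]2[C@H](OC(=O)/C=C(\C)CC)C1=O | intermediate
37 | 3α-hydroxy-4β,5β-dimethyl-8-oxo-7α-(prop-1-en-2-yl)-trans-decalin-9α-yl (2E)-3-methylpent-2-enoate | C=C(C)[C@@H]1C[C@]2(C)[C@@H](C)[C@H](O)CC[C@H]2[C@H](OC(=O)/C=C(\C)CC)C1=O | intermediate
38 | angelic acid, (2Z)-2-methylbut-2-enoic acid | C/C=C(/C)C(=O)O | starting material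
39 | angelic 2,4,6-trichlorobenzoic anhydride | C/C=C(/C)C(=O)OC(=O)c1c(Cl)cc(Cl)cc1Cl | intermediate
40 | CNP0301161.1; (3R,4R,5R,7S,9S,10R) in the numbering above; (1S,3S,4aR,5R,6R,8aR)-4a,5-dimethyl-6-{[(2Z)-2-methylbut-2-enoyl]oxy}-2-oxo-3-(prop-1-en-2-yl)decahydronaphthalen-1-yl (2E)-3-methylpent-2-enoate | C=C(C)[C@@H]1C[C@]2(C)[C@@H](C)[C@H](OC(=O)/C(C)=C\C)CC[C@H]2[C@H](OC(=O)/C=C(\C)CC)C1=O | target

Total step count: 26. Longest linear sequence: 26 steps (1 → 40; all other inputs are purchased).

Steps most likely to fail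

1. Step 11. The fully substituted diene terminus may react too slowly, so that the vinyl ketone polymerises or the diene isomerises under the strong Lewis acid, or the catalyst may discriminate the enone faces poorly. The fallback sets out from 16 and comes back at 21. The cycloaddition is run with an achiral promoter, Me2AlCl (CH2Cl2, −78 → 0 °C), the known way to take deca-1,7,9-trien-3-ones to cis-1-decalones, or thermally in toluene at 160 °C, to give racemic cis-decalenone F1. Treatment as in steps 12 to 14 then gives racemic trans-decalenone F2, racemic 9β-alcohol F3 and racemic 3α,9β-diol F4. The equatorial 3-hydroxyl of F4 is esterified with (S)-2-methoxy-2-phenylacetic acid (DCC, DMAP), and the two diastereomeric esters, 3-O-[(S)-methoxyphenylacetyl] diol F5 of the wanted series and its diastereomer F6 from the mirror-image diol, are separated by chromatography or crystallisation. K2CO3 in MeOH cleaves F5 to 21.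

2. Step 22. Coupling at the hindered enolate may stall, or the new double bond may migrate into conjugation with the ketone under the basic conditions. The fallback sets out from 30 and comes back at 33. The lithium enolate of 30 (LiN(i-Pr)2, THF, −78 °C) is transmetalated with ZnCl2 and added to acetone to give the 7α-(2-hydroxypropan-2-yl) ketone F7. Dehydration with SOCl2 and pyridine at 0 °C, an E2 elimination of the chlorosulfite towards a methyl group, then gives 33.

3. Step 20. Oxidation may occur at the wrong hydroxyl or run on to the diketone. The fallback sets out from 27 and comes back at 30, passing 29 by. Et3SiCl (1.05 equiv) and imidazole in DMF at −20 °C cap the more reactive equatorial 9α-hydroxyl to give the 9α-(triethylsilyloxy)-8α-alcohol F8. Dess–Martin oxidation of the remaining axial 8α-hydroxyl gives 30.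

Further compounds
F1 | step 11 | racemic cis-fused 4a,5-dimethyl-3,4,4a,7,8,8a-hexahydronaphthalen-1(2H)-one | C1C[C@]2(C)C(C)=CCC[C@@H]2C(=O)C1.C1C[C@@]2(C)C(C)=CCC[C@H]2C(=O)C1
F2 | step 11 | racemic trans-fused 4a,5-dimethyl-3,4,4a,7,8,8a-hexahydronaphthalen-1(2H)-one | C1C[C@]2(C)C(C)=CCC[C@H]2C(=O)C1.C1C[C@@]2(C)C(C)=CCC[C@@H]2C(=O)C1
F3 | step 11 | racemic trans-fused 4,5-dimethyldecal-3-en-9β-ol | C1C[C@]2(C)C(C)=CCC[C@H]2[C@@H](O)C1.C1C[C@@]2(C)C(C)=CCC[C@@H]2[C@H](O)C1
F4 | step 11 | racemic 4β,5β-dimethyl-trans-decalin-3α,9β-diol | C1C[C@]2(C)[C@@H](C)[C@H](O)CC[C@H]2[C@@H](O)C1.C1C[C@@]2(C)[C@H](C)[C@@H](O)CC[C@@H]2[C@H](O)C1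
F5 | step 11 | 3-O-[(2S)-2-methoxy-2-phenylacetyl] ester of 21 | C1C[C@]2(C)[C@@H](C)[C@H](OC(=O)[C@@H](OC)c3ccccc3)CC[C@H]2[C@@H](O)C1
F6 | step 11 | 3-O-[(2S)-2-methoxy-2-phenylacetyl] ester of the enantiomer of 21 | C1C[C@@]2(C)[C@H](C)[C@@H](OC(=O)[C@@H](OC)c3ccccc3)CC[C@@H]2[C@H](O)C1
F7 | step 22 | 3α-(tert-butyldimethylsilyloxy)-9α-(triethylsilyloxy)-7α-(2-hydroxypropan-2-yl)-4β,5β-dimethyl-trans-decalin-8-one | CC(C)(O)[C@@H]1C[C@]2(C)[C@@H](C)[C@H](O[Si](C)(C)C(C)(C)C)CC[C@H]2[C@H](O[Si](CC)(CC)CC)C1=O
F8 | step 20 | 3α-(tert-butyldimethylsilyloxy)-9α-(triethylsilyloxy)-4β,5β-dimethyl-trans-decalin-8α-ol | C1C[C@]2(C)[C@@H](C)[C@H](O[Si](C)(C)C(C)(C)C)CC[C@H]2[C@H](O[Si](CC)(CC)CC)[C@@H]1O
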